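Numbering: decalin C1–C10 (ring A = C1–C5 and C10, ring B = C5–C10), C11 = benzylic CH2. The retrosynthesis cuts the arene–CHO and arene–C11 bonds, then C5–C10 and C8–C9 of the decalin in one [4+2], then the chain at C2–C3 (aldol) and at the two diene double bonds (Wittig).
Enabling feature: the trisubstituted C1=C10 alkene, inside ring A and exocyclic to ring B, lies between the C5 methine and the quaternary C9, whose other neighbour is the C8 methine. It is the unreacted half of an allene C1=C10=C9 whose ester-conjugated C9=C10 bond serves as dienophile.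
Forward: the open chain is built from methyl hydroxypivalate, two Wittig reagents, pent-3-yn-2-one and CO; rings A and B then close together in one intramolecular Diels–Alder step; the preformed arene is joined afterwards at C11 and formylated.
Stereochemistry: C3 comes from a reagent-controlled boron aldol. The C1 carbinol (asymmetric transfer hydrogenation) is passed by anti SN2' carbonylation into the aR allene axis and from there to C9. C5 and C8 follow from the ester-endo approach and the E,Z geometry of the diene.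
Key step: step 11

Abbreviations: TBS = tert-butyldimethylsilyl, MOM = methoxymethyl, Ipc = isopinocampheyl, Dec = (1S,2R,4aR,6S)-6-[(TBS)oxy]-1,2,5,5-tetramethyl-1,2,3,4,4a,5,6,7-octahydronaphthalen-1-yl (bonded through its quaternary carbon, C9 of the decalin numbering).
Assumption: enol diisopinocampheylborinates of methyl ketones made from (−)-Ipc2BCl add to the Re face of aldehydes, so (+)-Ipc2BCl is specified for the Si-face (3S) aldol of step 6; should the sense be the opposite, the antipodal reagent is used and nothing else changes.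

Step 1
Reactants: 1 methyl 3-hydroxy-2,2-dimethylpropanoate
Product: 2 methyl 2,2-dimethyl-3-oxopropanoate
Conditions: (COCl)2, DMSO, CH2Cl2, −78 °C; Et3N, −78 → 0 °C
Reagents that add atoms: none
Why: Swern oxidation converts the neopentyl primary alcohol into the non-enolisable aldehyde without over-oxidation, the ester being inert.

Step 2
Reactants: 2 methyl 2,2-dimethyl-3-oxopropanoate; 3 (triphenylphosphoranylidene)acetaldehyde
Product: 4 methyl (3E)-2,2-dimethyl-5-oxopent-3-enoate
Conditions: toluene, 80 °C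
Reagents that add atoms: none
Why: Wittig reaction of the stabilised formyl ylide is E-selective, and the ester-activated aldehyde 2 should be consumed before the less electrophilic conjugated enal product is homologated again.

Step 3
Reactants: 4 methyl (3E)-2,2-dimethyl-5-oxopent-3-enoate; 5 ethyltriphenylphosphonium bromide
Product: 7 methyl (3E,5Z)-2,2-dimethylhepta-3,5-dienoate, via ethylidenetriphenylphosphorane 6 (not isolated)
Conditions: 5, NaN(SiMe3)2, THF, 0 °C; then 4, −78 °C → rt
Reagents that add atoms: none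
Why: Z-selective Wittig reaction of the non-stabilised ylide under lithium-free conditions (kinetic cis-oxaphosphetane) attacks only the aldehyde and leaves the E alkene and the ester untouched, which gives the E,Z diene.

Step 4
Reactants: 7 methyl (3E,5Z)-2,2-dimethylhepta-3,5-dienoate
Product: 8 (3E,5Z)-2,2-dimethylhepta-3,5-dien-1-ol
Conditions: LiAlH4, Et2O, 0 °C
Reagents that add atoms: none
Why: Hydride reduction of the ester to the primary alcohol does not touch the unactivated diene.

Step 5
Reactants: 8 (3E,5Z)-2,2-dimethylhepta-3,5-dien-1-ol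
Product: 9 (3E,5Z)-2,2-dimethylhepta-3,5-dienal
Conditions: Dess–Martin periodinane, NaHCO3, CH2Cl2, 0 °C → rt
Reagents that add atoms: none
Why: Dess–Martin oxidation under buffered conditions gives the aldehyde, whose quaternary α-carbon rules out enolisation and migration of the diene into conjugation.

Step 6
Reactants: 9 (3E,5Z)-2,2-dimethylhepta-3,5-dienal; 10 pent-3-yn-2-one
Product: 13 (6S,8E,10Z)-6-hydroxy-7,7-dimethyldodeca-8,10-dien-2-yn-4-one, via enol diisopinocampheylborinate 11 (not isolated), via boron aldolate 12 (not isolated)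
Conditions: 10, (+)-Ipc2BCl, Et3N, Et2O, 0 °C; then 9, −78 → −20 °C; then H2O2, MeOH, pH 7 buffer, 0 °C
Reagents that add atoms: none
Why: Reagent-controlled boron aldol reaction (Paterson type) of the methyl ketone enol borinate through a cyclic transition state adds to the Si face of the aldehyde and sets C6 of 13 (C3 of the decalin) as S, and any 6R material is expected to be removed as a diastereomer after step 8.

Step 7
Reactants: 13 (6S,8E,10Z)-6-hydroxy-7,7-dimethyldodeca-8,10-dien-2-yn-4-one
Product: 14 (6S,8E,10Z)-6-[(TBS)oxy]-7,7-dimethyldodeca-8,10-dien-2-yn-4-one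
Conditions: TBSOTf, 2,6-lutidine, CH2Cl2, −78 °C
Reagents that add atoms: tert-butyldimethylsilyl trifluoromethanesulfonate, CC(C)(C)[Si](C)(C)OS(=O)(=O)C(F)(F)F
Why: Silylation with the silyl triflate and a hindered base at low temperature protects the hindered secondary alcohol faster than retro-aldol cleavage or β-elimination can occur.

Step 8
Reactants: 14 (6S,8E,10Z)-6-[(TBS)oxy]-7,7-dimethyldodeca-8,10-dien-2-yn-4-one
Product: 15 (4S,6S,8E,10Z)-6-[(TBS)oxy]-7,7-dimethyldodeca-8,10-dien-2-yn-4-ol
Conditions: Ru[(S,S)-TsNCHPhCHPhNH](p-cymene) (2 mol %), i-PrOH, rt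
Reagents that add atoms: none
Why: Noyori asymmetric transfer hydrogenation of the ynone is catalyst-controlled, the (S,S) catalyst delivering hydride so that the alkynyl carbinol C4 (C1 of the decalin) becomes S whatever the neighbouring silyloxy centre, while alkyne and diene are untouched.

Step 9
Reactants: 15 (4S,6S,8E,10Z)-6-[(TBS)oxy]-7,7-dimethyldodeca-8,10-dien-2-yn-4-ol
Product: 16 (4S,6S,8E,10Z)-6-[(TBS)oxy]-7,7-dimethyldodeca-8,10-dien-2-yn-4-yl methanesulfonate
Conditions: MsCl, Et3N, CH2Cl2, −40 → 0 °C; used without chromatography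
Reagents that add atoms: methanesulfonyl chloride, CS(=O)(=O)Cl
Why: O-Sulfonylation forms the propargylic mesylate with retention because the C–O bond is not touched.

Step 10
Reactants: 16 (4S,6S,8E,10Z)-6-[(TBS)oxy]-7,7-dimethyldodeca-8,10-dien-2-yn-4-yl methanesulfonate; 17 carbon monoxide
Product: 18 methyl (aR,6S,8E,10Z)-6-[(TBS)oxy]-2,7,7-trimethyldodeca-2,3,8,10-tetraenoate
Conditions: Pd(PPh3)4 (5 mol %), CO (1 atm), MeOH, 2,6-lutidine, THF, 0 °C → rt
Reagents that add atoms: methanol, CO
Why: In this palladium-catalysed carbonylation of a propargylic mesylate (Tsuji type), zerovalent palladium displaces the mesylate in an anti SN2' sense to an allenylpalladium species and CO insertion and methanolysis proceed with retention, so the 4S carbinol is translated into the aR allene axis.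

Step 11
Reactants: 18 methyl (aR,6S,8E,10Z)-6-[(TBS)oxy]-2,7,7-trimethyldodeca-2,3,8,10-tetraenoate
Product: 19 methyl (1S,2R,4aR,6S)-6-[(TBS)oxy]-1,2,5,5-tetramethyl-1,2,4a,5,6,7-hexahydronaphthalene-1-carboxylate
Conditions: Me2AlCl (1.5 equiv), CH2Cl2, −78 → −20 °C
Reagents that add atoms: none
Why: Proposed new method: Me2AlCl binds the ester carbonyl and lowers the LUMO of the conjugated C9=C10 bond of the allene only, so the tethered E,Z-diene should add across it in a concerted but asynchronous intramolecular [4+2] in which C5–C10 bond formation leads and the orthogonal C1=C10 π bond is left behind; the closest known reaction types are Lewis acid-promoted intermolecular Diels–Alder additions to the conjugated bond of 2-methyl-2,3-dienoates (quaternary α-carbon, axis-to-centre transfer), intramolecular Diels–Alder reactions of tethered allenes at their distal double bond (allenyl ethers, allenecarboxamides) and type 1 intramolecular Diels–Alder reactions of 1,7,9-decatrienes. Ring B closes as the cyclohexene of the cycloaddition through both new bonds (C5–C10 and C8–C9); ring A closes through the C5–C10 bond alone, as a six-membered ring over the four-atom tether C1–C2–C3–C4, exo with respect to the reacting C9=C10 bond (C9 stays outside ring A) and with the spectator allene bond ending as the endocyclic C1=C10 alkene. C9 is set by the aR axis: the substituents on C1 lie in the plane of the reacting π orbitals, so only the face of C9=C10 toward which C2 points can reach the diene. C5 and C8 are set relative to C9 by the ester-endo approach (ester under C6–C7, C9 methyl exo) together with the diene geometry, the E bond placing C4 outside and the Z bond placing the C8 methyl inside, hence C8 methyl cis to the C9 methyl and trans to C4. The step needs site selectivity (secured because only C9=C10 is conjugated and activated, whereas addition to C1=C10 would have to close a five-membered or bridged ring), one diene face (endo preference of the aluminium-bound ester, matched with a chair-like tether that carries the C3 silyloxy group pseudo-equatorially) and a rate that outruns the 1,5-hydrogen shift of the Z-pentadienyl unit (low temperature, a slim sp-hybridised C10, and a C4 gem-dimethyl group that favours the folded conformer and has no hydrogen to shift).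

Step 12
Reactants: 19 methyl (1S,2R,4aR,6S)-6-[(TBS)oxy]-1,2,5,5-tetramethyl-1,2,4a,5,6,7-hexahydronaphthalene-1-carboxylate
Product: 20 [(1S,2R,4aR,6S)-6-[(TBS)oxy]-1,2,5,5-tetramethyl-1,2,4a,5,6,7-hexahydronaphthalen-1-yl]methanol
Conditions: LiAlH4, THF, 0 °C → rt
Reagents that add atoms: none
Why: Hydride reduction of the hindered neopentyl ester gives the primary alcohol while the silyl ether and both alkenes are inert.

Step 13
Reactants: 20 [(1S,2R,4aR,6S)-6-[(TBS)oxy]-1,2,5,5-tetramethyl-1,2,4a,5,6,7-hexahydronaphthalen-1-yl]methanol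
Product: 21 Dec-methanol, [(1S,2R,4aR,6S)-6-[(TBS)oxy]-1,2,5,5-tetramethyl-1,2,3,4,4a,5,6,7-octahydronaphthalen-1-yl]methanol
Conditions: TsNHNH2, NaOAc, DME/H2O, 85 °C
Reagents that add atoms: none
Why: Diimide reduction, with diimide formed in situ from the sulfonyl hydrazide, transfers H2 in a concerted syn fashion to the cis-disubstituted C6=C7 alkene much faster than to the trisubstituted and more hindered C1=C10 alkene, without double-bond migration and without creating a stereocentre.

Step 14
Reactants: 21 Dec-methanol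
Product: 22 Dec-carbaldehyde, (1S,2R,4aR,6S)-6-[(TBS)oxy]-1,2,5,5-tetramethyl-1,2,3,4,4a,5,6,7-octahydronaphthalene-1-carbaldehyde
Conditions: Dess–Martin periodinane, NaHCO3, CH2Cl2, rt
Reagents that add atoms: none
Why: Dess–Martin oxidation of the neopentyl primary alcohol gives an aldehyde on a quaternary carbon, so C9 cannot epimerise.

Step 15
Reactants: 23 3,5-dihydroxybenzyl alcohol
Product: 24 [3,5-bis(methoxymethoxy)phenyl]methanol
Conditions: MOMCl (2.2 equiv), K2CO3, acetone, 0 °C → rt
Reagents that add atoms: chloromethyl methyl ether, COCCl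
Why: Williamson-type O-alkylation, in which carbonate deprotonates only the two phenols so that the benzylic alcohol stays free.

Step 16
Reactants: 24 [3,5-bis(methoxymethoxy)phenyl]methanol
Product: 25 tert-butyl{[3,5-bis(methoxymethoxy)phenyl]methoxy}dimethylsilane
Conditions: TBSCl, imidazole, DMF, rt
Reagents that add atoms: tert-butyldimethylsilyl chloride, CC(C)(C)[Si](C)(C)Cl
Why: Standard silylation of the primary alcohol, chosen so that this oxygen is later freed by fluoride together with the C3 silyl ether and not by the stronger acid an alkyl MOM ether would need.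

Step 17
Reactants: 25 tert-butyl{[3,5-bis(methoxymethoxy)phenyl]methoxy}dimethylsilane; 22 Dec-carbaldehyde
Product: 27 {4-[(TBS-oxy)methyl]-2,6-bis(methoxymethoxy)phenyl}(Dec)methanol (both C11 epimers), via aryllithium 26 (not isolated)
Conditions: 25, n-BuLi, THF, 0 °C; then 22, −78 → 0 °C
Reagents that add atoms: none
Why: Directed ortho-metalation occurs at the ring position flanked by both OMOM groups and the aryllithium adds 1,2 to the non-enolisable aldehyde, the new C11 carbinol centre being formed without control because step 19 removes it.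

Step 18
Reactants: 27 {4-[(TBS-oxy)methyl]-2,6-bis(methoxymethoxy)phenyl}(Dec)methanol
Product: 30 O-[{4-[(TBS-oxy)methyl]-2,6-bis(methoxymethoxy)phenyl}(Dec)methyl] S-methyl carbonodithioate, via sodium alkoxide 28 (not isolated), via sodium xanthate 29 (not isolated)
Conditions: NaH, imidazole (cat.), THF, 0 °C → rt; CS2; then MeI
Reagents that add atoms: carbon disulfide, S=C=S; iodomethane, CI
Why: Xanthate formation (alkoxide, CS2, then S-methylation) prepares the hindered benzylic alcohol for radical deoxygenation.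

Step 19
Reactants: 30 O-[{4-[(TBS-oxy)methyl]-2,6-bis(methoxymethoxy)phenyl}(Dec)methyl] S-methyl carbonodithioate
Product: 31 tert-butyl{[4-(Dec-methyl)-3,5-bis(methoxymethoxy)phenyl]methoxy}dimethylsilane
Conditions: Bu3SnH, AIBN (cat.), toluene, 100 °C
Reagents that add atoms: none
Why: Barton–McCombie deoxygenation, in which the stannyl radical adds to the thiocarbonyl group, β-scission gives the benzylic C11 radical and this takes hydrogen from Bu3SnH, under neutral conditions that MOM and silyl ethers tolerate.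

Step 20
Reactants: 31 tert-butyl{[4-(Dec-methyl)-3,5-bis(methoxymethoxy)phenyl]methoxy}dimethylsilane
Product: 33 6-[(TBS-oxy)methyl]-3-(Dec-methyl)-2,4-bis(methoxymethoxy)benzaldehyde, via aryllithium 32 (not isolated)
Conditions: n-BuLi, TMEDA, THF, −20 → 0 °C; then DMF, −78 °C → rt
Reagents that add atoms: N,N-dimethylformamide, CN(C)C=O
Why: Directed ortho-metalation followed by formylation with DMF gives a single aldehyde, because the only free ring positions are the two symmetry-equivalent ones ortho to an OMOM group.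

Step 21
Reactants: 33 6-[(TBS-oxy)methyl]-3-(Dec-methyl)-2,4-bis(methoxymethoxy)benzaldehyde
Product: 34 6-(hydroxymethyl)-3-{[(1S,2R,4aR,6S)-6-hydroxy-1,2,5,5-tetramethyl-1,2,3,4,4a,5,6,7-octahydronaphthalen-1-yl]methyl}-2,4-bis(methoxymethoxy)benzaldehyde
Conditions: Bu4NF, THF, 50 °C
Reagents that add atoms: none
Why: Fluoride cleaves both silyl ethers through Si–F bond formation without affecting the MOM ethers, the aldehyde or the alkene.

Step 22
Reactants: 34 6-(hydroxymethyl)-3-{[(1S,2R,4aR,6S)-6-hydroxy-1,2,5,5-tetramethyl-1,2,3,4,4a,5,6,7-octahydronaphthalen-1-yl]methyl}-2,4-bis(methoxymethoxy)benzaldehyde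
Product: 35 2,4-dihydroxy-6-(hydroxymethyl)-3-{[(1S,2R,4aR,6S)-6-hydroxy-1,2,5,5-tetramethyl-1,2,3,4,4a,5,6,7-octahydronaphthalen-1-yl]methyl}benzaldehyde (CNP0348277.4)
Conditions: 2 M aq HCl, THF, rt → 40 °C
Reagents that add atoms: none
Why: Dilute aqueous acid hydrolyses the two aryl MOM acetals, which the formyl group activates, under conditions expected to be too mild for addition of the phenol to the C1=C10 alkene and, with no alcohol solvent, without acetal formation at the aldehyde.

Compound list
1 | methyl 3-hydroxy-2,2-dimethylpropanoate | COC(=O)C(C)(C)CO | starting material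
2 | methyl 2,2-dimethyl-3-oxopropanoate | COC(=O)C(C)(C)C=O | intermediate
3 | (triphenylphosphoranylidene)acetaldehyde | O=CC=P(c1ccccc1)(c1ccccc1)c1ccccc1 | starting material
4 | methyl (3E)-2,2-dimethyl-5-oxopent-3-enoate | COC(=O)C(C)(C)/C=C/C=O | intermediate
5 | ethyltriphenylphosphonium bromide | CC[P+](c1ccccc1)(c1ccccc1)c1ccccc1.[Br-] | starting material
6 | ethylidenetriphenylphosphorane | CC=P(c1ccccc1)(c1ccccc1)c1ccccc1 | intermediate
7 | methyl (3E,5Z)-2,2-dimethylhepta-3,5-dienoate | C/C=C\C=C\C(C)(C)C(=O)OC | intermediate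
8 | (3E,5Z)-2,2-dimethylhepta-3,5-dien-1-ol | C/C=C\C=C\C(C)(C)CO | intermediate
9 | (3E,5Z)-2,2-dimethylhepta-3,5-dienal | C/C=C\C=C\C(C)(C)C=O | intermediate
10 | pent-3-yn-2-one | CC#CC(C)=O | starting material
11 | pent-1-en-3-yn-2-yl diisopinocampheylborinate (Ipc groups of (+)-Ipc2BCl) | C=C(C#CC)OB([C@H]1C[C@H]2C[C@@H]([C@@H]1C)C2(C)C)[C@H]1C[C@H]2C[C@@H]([C@@H]1C)C2(C)C | intermediate
12 | O-diisopinocampheylboryl derivative of 13 (boron aldolate) | C/C=C\C=C\C(C)(C)[C@@H](OB([C@H]1C[C@H]2C[C@@H]([C@@H]1C)C2(C)C)[C@H]1C[C@H]2C[C@@H]([C@@H]1C)C2(C)C)CC(=O)C#CC | intermediate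
13 | (6S,8E,10Z)-6-hydroxy-7,7-dimethyldodeca-8,10-dien-2-yn-4-one | C/C=C\C=C\C(C)(C)[C@@H](O)CC(=O)C#CC | intermediate
14 | (6S,8E,10Z)-6-[(TBS)oxy]-7,7-dimethyldodeca-8,10-dien-2-yn-4-one | C/C=C\C=C\C(C)(C)[C@@H](O[Si](C)(C)C(C)(C)C)CC(=O)C#CC | intermediate
15 | (4S,6S,8E,10Z)-6-[(TBS)oxy]-7,7-dimethyldodeca-8,10-dien-2-yn-4-ol | C/C=C\C=C\C(C)(C)[C@@H](O[Si](C)(C)C(C)(C)C)C[C@H](O)C#CC | intermediate
16 | (4S,6S,8E,10Z)-6-[(TBS)oxy]-7,7-dimethyldodeca-8,10-dien-2-yn-4-yl methanesulfonate | C/C=C\C=C\C(C)(C)[C@@H](O[Si](C)(C)C(C)(C)C)C[C@H](OS(C)(=O)=O)C#CC | intermediate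
17 | carbon monoxide | [C-]#[O+] | starting material
18 | methyl (aR,6S,8E,10Z)-6-[(TBS)oxy]-2,7,7-trimethyldodeca-2,3,8,10-tetraenoate (allene axis aR = M, not carried by the SMILES string) | C/C=C\C=C\C(C)(C)[C@@H](O[Si](C)(C)C(C)(C)C)CC=C=C(C)C(=O)OC | intermediate
19 | methyl (1S,2R,4aR,6S)-6-[(TBS)oxy]-1,2,5,5-tetramethyl-1,2,4a,5,6,7-hexahydronaphthalene-1-carboxylate | C[C@@H]1C=C[C@@H]2C(=CC[C@H](O[Si](C)(C)C(C)(C)C)C2(C)C)[C@@]1(C)C(=O)OC | intermediate
20 | [(1S,2R,4aR,6S)-6-[(TBS)oxy]-1,2,5,5-tetramethyl-1,2,4a,5,6,7-hexahydronaphthalen-1-yl]methanol | C[C@@H]1C=C[C@@H]2C(=CC[C@H](O[Si](C)(C)C(C)(C)C)C2(C)C)[C@@]1(C)CO | intermediate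
21 | [(1S,2R,4aR,6S)-6-[(TBS)oxy]-1,2,5,5-tetramethyl-1,2,3,4,4a,5,6,7-octahydronaphthalen-1-yl]methanol (Dec-methanol) | C[C@@H]1CC[C@@H]2C(=CC[C@H](O[Si](C)(C)C(C)(C)C)C2(C)C)[C@@]1(C)CO | intermediate
22 | (1S,2R,4aR,6S)-6-[(TBS)oxy]-1,2,5,5-tetramethyl-1,2,3,4,4a,5,6,7-octahydronaphthalene-1-carbaldehyde (Dec-carbaldehyde) | C[C@@H]1CC[C@@H]2C(=CC[C@H](O[Si](C)(C)C(C)(C)C)C2(C)C)[C@@]1(C)C=O | intermediate
23 | 3,5-dihydroxybenzyl alcohol | OCc1cc(O)cc(O)c1 | starting material
24 | [3,5-bis(methoxymethoxy)phenyl]methanol | COCOc1cc(CO)cc(OCOC)c1 | intermediate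
25 | tert-butyl{[3,5-bis(methoxymethoxy)phenyl]methoxy}dimethylsilane | COCOc1cc(CO[Si](C)(C)C(C)(C)C)cc(OCOC)c1 | intermediate
26 | {4-[(TBS-oxy)methyl]-2,6-bis(methoxymethoxy)phenyl}lithium | [Li]c1c(OCOC)cc(CO[Si](C)(C)C(C)(C)C)cc1OCOC | intermediate
27 | {4-[(TBS-oxy)methyl]-2,6-bis(methoxymethoxy)phenyl}(Dec)methanol, both epimers at the carbinol carbon C11 | C[C@@H]1CC[C@@H]2C(=CC[C@H](O[Si](C)(C)C(C)(C)C)C2(C)C)[C@@]1(C)C(O)c1c(OCOC)cc(CO[Si](C)(C)C(C)(C)C)cc1OCOC | intermediate
28 | sodium alkoxide of 27 | C[C@@H]1CC[C@@H]2C(=CC[C@H](O[Si](C)(C)C(C)(C)C)C2(C)C)[C@@]1(C)C([O-])c1c(OCOC)cc(CO[Si](C)(C)C(C)(C)C)cc1OCOC.[Na+] | intermediate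
29 | sodium O-alkyl dithiocarbonate (xanthate salt) of 27 | C[C@@H]1CC[C@@H]2C(=CC[C@H](O[Si](C)(C)C(C)(C)C)C2(C)C)[C@@]1(C)C(OC(=S)[S-])c1c(OCOC)cc(CO[Si](C)(C)C(C)(C)C)cc1OCOC.[Na+] | intermediate
30 | O-[{4-[(TBS-oxy)methyl]-2,6-bis(methoxymethoxy)phenyl}(Dec)methyl] S-methyl carbonodithioate | C[C@@H]1CC[C@@H]2C(=CC[C@H](O[Si](C)(C)C(C)(C)C)C2(C)C)[C@@]1(C)C(OC(=S)SC)c1c(OCOC)cc(CO[Si](C)(C)C(C)(C)C)cc1OCOC | intermediate
31 | tert-butyl{[4-(Dec-methyl)-3,5-bis(methoxymethoxy)phenyl]methoxy}dimethylsilane | C[C@@H]1CC[C@@H]2C(=CC[C@H](O[Si](C)(C)C(C)(C)C)C2(C)C)[C@@]1(C)Cc1c(OCOC)cc(CO[Si](C)(C)C(C)(C)C)cc1OCOC | intermediate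
32 | {6-[(TBS-oxy)methyl]-3-(Dec-methyl)-2,4-bis(methoxymethoxy)phenyl}lithium | C[C@@H]1CC[C@@H]2C(=CC[C@H](O[Si](C)(C)C(C)(C)C)C2(C)C)[C@@]1(C)Cc1c(OCOC)cc(CO[Si](C)(C)C(C)(C)C)c([Li])c1OCOC | intermediate
33 | 6-[(TBS-oxy)methyl]-3-(Dec-methyl)-2,4-bis(methoxymethoxy)benzaldehyde | C[C@@H]1CC[C@@H]2C(=CC[C@H](O[Si](C)(C)C(C)(C)C)C2(C)C)[C@@]1(C)Cc1c(OCOC)cc(CO[Si](C)(C)C(C)(C)C)c(C=O)c1OCOC | intermediate
34 | 6-(hydroxymethyl)-3-{[(1S,2R,4aR,6S)-6-hydroxy-1,2,5,5-tetramethyl-1,2,3,4,4a,5,6,7-octahydronaphthalen-1-yl]methyl}-2,4-bis(methoxymethoxy)benzaldehyde | C[C@@H]1CC[C@@H]2C(=CC[C@H](O)C2(C)C)[C@@]1(C)Cc1c(OCOC)cc(CO)c(C=O)c1OCOC | intermediate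
35 | 2,4-dihydroxy-6-(hydroxymethyl)-3-{[(1S,2R,4aR,6S)-6-hydroxy-1,2,5,5-tetramethyl-1,2,3,4,4a,5,6,7-octahydronaphthalen-1-yl]methyl}benzaldehyde (CNP0348277.4; 3S,5R,8R,9S in decalin numbering) | C[C@@H]1CC[C@@H]2C(=CC[C@H](O)C2(C)C)[C@@]1(C)Cc1c(O)cc(CO)c(C=O)c1O | target

Total step count: 22. Longest linear sequence: 20 steps (steps 1–14 and 17–22); the arene branch (steps 15 and 16) joins at step 17.

Steps most likely to fail

1. Step 11, the step that carries the label "Proposed new method:". Three things may go wrong. Diene-face control may erode, because in the ester-endo approach the exo methyl group on C9 has to pass the inside methyl group on C8. A stepwise, cationic course after C5–C10 bond formation may scramble C8. The cycloaddition may be so slow that the 1,5-hydrogen shift of the Z-diene or isomerisation of the allenoate to a conjugated dienoate wins. The fallback uses known chemistry, sets out from ynone 14 and comes back to the route at carbinol 20. The ynone itself serves as dienophile in a Lewis acid-promoted (Me2AlCl, CH2Cl2) or thermal intramolecular Diels–Alder reaction of the dienynone type. This forms the same two bonds (C5–C10 and C8–C9) with no endo/exo question and should give the bicyclic dienone F1. Copper-catalysed conjugate addition of (isopropoxydimethylsilyl)methylmagnesium chloride (CuBr·SMe2, THF) to C9, anti to the C8 methyl group, with trapping of the C1 enolate by PhNTf2, would give the enol triflate F2. Palladium-catalysed formate reduction (Pd(OAc)2, PPh3, Bu3N, HCO2H, DMF) would remove the triflate and leave the C1=C10 alkene in the silane F3. Tamao oxidation (H2O2, KF, KHCO3, THF/MeOH) would then give 20.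

2. Step 6. Enolisation of the Michael-accepting ynone by the chloroborane and amine may be incomplete or unselective, addition to the hindered aldehyde may be slow, and the enantioface selectivity of methyl ketone borinates is expected to be only moderate. The fallback sets out from 9 and 10 and comes back at 15; it forms the C–C bond without stereocontrol and resolves through the catalyst-controlled reduction. The lithium enolate of 10 (LiN(SiMe3)2, THF, −78 °C) adds to 9 to give the racemic aldol adduct F4. Silylation as in step 7 gives the racemic silyl ether F5. The transfer hydrogenation of step 8 then converts the two enantiomers into 15 and its (4S,6R) diastereomer F6, which are separated by chromatography.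

3. Step 20. The base may deprotonate the benzylic CH2OSi position (followed by silyl migration) or C11 instead of the ring, or metalation of the crowded arene may stay incomplete. The fallback sets out from 31 and comes back at 33. Electrophilic bromination (NBS, MeCN, 0 °C) of the electron-rich ring can only occur at the same two equivalent positions and gives the aryl bromide F7. Bromine–lithium exchange (n-BuLi, THF, −78 °C) and DMF then deliver 33.

Further compounds
F1 | step 11 | (3S,4aS,7R)-3-[(TBS)oxy]-4,4,7,8-tetramethyl-3,4,4a,7-tetrahydronaphthalen-1(2H)-one | C[C@@H]1C=C[C@@H]2C(=C1C)C(=O)C[C@H](O[Si](C)(C)C(C)(C)C)C2(C)C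
F2 | step 11 | (3S,4aS,7R,8S)-3-[(TBS)oxy]-8-{[dimethyl(propan-2-yloxy)silyl]methyl}-4,4,7,8-tetramethyl-2,3,4,4a,7,8-hexahydronaphthalen-1-yl trifluoromethanesulfonate | C[C@@H]1C=C[C@@H]2C(=C(OS(=O)(=O)C(F)(F)F)C[C@H](O[Si](C)(C)C(C)(C)C)C2(C)C)[C@@]1(C)C[Si](C)(C)OC(C)C
F3 | step 11 | {[(1S,2R,4aR,6S)-6-[(TBS)oxy]-1,2,5,5-tetramethyl-1,2,4a,5,6,7-hexahydronaphthalen-1-yl]methyl}dimethyl(propan-2-yloxy)silane | C[C@@H]1C=C[C@@H]2C(=CC[C@H](O[Si](C)(C)C(C)(C)C)C2(C)C)[C@@]1(C)C[Si](C)(C)OC(C)C
F4 | step 6 | racemic (8E,10Z)-6-hydroxy-7,7-dimethyldodeca-8,10-dien-2-yn-4-one | C/C=C\C=C\C(C)(C)C(O)CC(=O)C#CC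
F5 | step 6 | racemic (8E,10Z)-6-[(TBS)oxy]-7,7-dimethyldodeca-8,10-dien-2-yn-4-one | C/C=C\C=C\C(C)(C)C(O[Si](C)(C)C(C)(C)C)CC(=O)C#CC
F6 | step 6 | (4S,6R,8E,10Z)-6-[(TBS)oxy]-7,7-dimethyldodeca-8,10-dien-2-yn-4-ol | C/C=C\C=C\C(C)(C)[C@H](O[Si](C)(C)C(C)(C)C)C[C@H](O)C#CC
F7 | step 20 | tert-butyl{[2-bromo-4-(Dec-methyl)-3,5-bis(methoxymethoxy)phenyl]methoxy}dimethylsilane | C[C@@H]1CC[C@@H]2C(=CC[C@H](O[Si](C)(C)C(C)(C)C)C2(C)C)[C@@]1(C)Cc1c(OCOC)cc(CO[Si](C)(C)C(C)(C)C)c(Br)c1OCOC
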